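**Overview**

Numbering (longipinane): C1 ketone, C2=C3 (methyl on C3), C4 and C11 the bridgehead CH groups, C5 the CH beside C6Me2, C7 bearing the methacrylate, C8 the CH2, C9 bearing the isobutyrate, C10 the quaternary C–CH3.
Enabling feature: the four-membered ring C4–C5–C11–C10 is spanned across C4/C11 by the bridge C3–C2–C1 on one face and across C5/C10 by the chain C6–C7–C8–C9 on the other. Ring plus first bridge is a bicyclo[3.1.1]heptane, so C5 can be read as a former ketene carbonyl and the C10–C11 bond as a former E-trisubstituted alkene three atoms away from the ketene α-carbon C4.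
Retrosynthetic cuts: both ester C–O bonds; C5–C6 (aldol retron once C5 carries OH and C7 is a ketone); C5–C11 and C4–C10 together (ketene plus alkene); C1–C2 (vinylogous aldol); C8–C9 (aldol); C10=C11 (Wittig).
Forward order: a Wittig reaction and two aldol unions give an acyclic C15 trienoyl chloride. One cycloaddition then forms the cyclobutanone and the six-membered ring, a reductive aldol closes the seven-membered ring, and ester placement, removal of the C5 hydroxyl and unveiling of the enone finish the route.
Stereochemistry: C9 comes from a chiral boron enolate and a temporary C1 carbinol from a chiral catalyst. C4, C10 and C11 come from the E alkene geometry and the C1 centre in the cycloaddition, C5 from the tether and then the cage, and C7 from C9 by intramolecular hydride transfer.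

Key step: step 10

Remark: Re-face attack on the aldehyde is assumed for the enolate made with (−)-Ipc2BCl and Si-face attack for the (S,S)-bisphosphoramide; should either controller show the opposite sense, its mirror image is used and nothing else changes.

**Route**

Step 1
Reactants: 1 2,2-dimethoxyacetaldehyde; 2 2-(triphenylphosphoranylidene)propanal
Product: 3 (E)-4,4-dimethoxy-2-methylbut-2-enal
Conditions: 1 (60 wt% in H2O, 1.2 equiv), 2, CH2Cl2, 23 °C
Reagents that add atoms: none
Why: A Wittig olefination with a stabilised, α-branched ylide is reliably E-selective, and the activated α,α-dialkoxy aldehyde 1 reacts much faster than the conjugated aldehyde of 3, so a second olefination is not expected.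

Step 2
Reactants: 4 3-methylbut-3-en-2-one; 3 (E)-4,4-dimethoxy-2-methylbut-2-enal
Product: 6 (5R,6E)-5-hydroxy-8,8-dimethoxy-2,6-dimethylocta-1,6-dien-3-one, via diisopinocampheylboron enolate 5 (not isolated)
Conditions: 4, (−)-Ipc2BCl, Et3N, Et2O, 0 °C; 3, −78 to −20 °C; H2O2, MeOH, pH 7 buffer, 0 °C
Reagents that add atoms: none
Why: In this boron-mediated methyl ketone aldol addition 4 can enolise only at its methyl group and the isopinocampheyl ligands of 5 steer the cyclic transition state to the Re face of 3, which sets C9 as R; the moderate enantioselectivity typical of methyl ketones is acceptable because the catalyst-controlled centre of step 6 turns most of the minor enantiomer into a separable diastereomer.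

Step 3
Reactants: 6 C9 aldol adduct
Product: 7 (5R,6E)-5-(tert-butyldimethylsilyloxy)-8,8-dimethoxy-2,6-dimethylocta-1,6-dien-3-one
Conditions: TBSOTf (1.1 equiv), 2,6-lutidine, CH2Cl2, −78 °C
Reagents that add atoms: tert-butyldimethylsilyl triflate, CC(C)(C)[Si](C)(C)OS(=O)(=O)C(F)(F)F
Why: Silyl ether formation with a silyl triflate and a hindered base at low temperature is fast enough to outrun retro-aldol cleavage, oxa-Michael closure onto the enone and enol silylation of the ketone.

Step 4
Reactants: 7 C9 silyl ether acetal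
Product: 8 (2E,4R)-4-(tert-butyldimethylsilyloxy)-3,7-dimethyl-6-oxoocta-2,7-dienal
Conditions: PPTS (cat.), THF–H2O (4:1), 23 °C
Reagents that add atoms: water, O
Why: Acid-catalysed acetal hydrolysis runs through an allyl-stabilised oxocarbenium ion, so a pyridinium salt suffices and leaves the TBS ether and the thermodynamically preferred E alkene untouched.

Step 5
Reactants: 9 methyl 3-methylbut-2-enoate
Product: 11 tert-butyl[(1-methoxy-3-methylbuta-1,3-dien-1-yl)oxy]dimethylsilane, via lithium dienolate 10 (not isolated)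
Conditions: LDA, THF, −78 °C; TBSCl, DMPU, −78 to 0 °C
Reagents that add atoms: tert-butyldimethylsilyl chloride, CC(C)(C)[Si](C)(C)Cl
Why: Kinetic γ-deprotonation to the extended enolate followed by O-silylation is the standard silyl dienol ether (silyl ketene acetal) synthesis, and the geometry of the ketene acetal has no bearing on the next step.

Step 6
Reactants: 8 C1 aldehyde; 11 silyl dienolate
Product: 12 methyl (2E,5S,6E,8R)-8-(tert-butyldimethylsilyloxy)-5-hydroxy-3,7,11-trimethyl-10-oxododeca-2,6,11-trienoate
Conditions: SiCl4 (1.1 equiv), (S,S)-bisphosphoramide (5 mol %; two N,N'-dimethyl-1,1'-binaphthyl-2,2'-diamine phosphoramide units joined through N,N'-dimethylpentane-1,5-diamine), iPr2NEt (10 mol %), CH2Cl2, −78 °C; aq NaHCO3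
Reagents that add atoms: none
Why: In this catalytic enantioselective vinylogous Mukaiyama aldol addition the chiral trichlorosilyl cation activates the aldehyde but not the ketone, the dienolate reacts at its unhindered γ-terminus to join C2 to C1 and give the E enoate, and the catalyst directs attack to the Si face so that C1 becomes S regardless of the remote C9 centre.

Step 7
Reactants: 12 C1 carbinol
Product: 13 methyl (2E,5S,6E,8R)-8-(tert-butyldimethylsilyloxy)-5-(tert-butyldiphenylsilyloxy)-3,7,11-trimethyl-10-oxododeca-2,6,11-trienoate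
Conditions: TBDPSCl, imidazole, DMAP (cat.), CH2Cl2, 23 °C
Reagents that add atoms: tert-butyldiphenylsilyl chloride, CC(C)(C)[Si](Cl)(c1ccccc1)c1ccccc1
Why: Imidazole-promoted silylation occurs at the only free hydroxyl, and TBDPS is chosen because it outlasts the later removal of the TBS ether and marks one face of the alkene in step 10.

Step 8
Reactants: 13 fully protected methyl trienoate
Product: 14 (2E,5S,6E,8R)-8-(tert-butyldimethylsilyloxy)-5-(tert-butyldiphenylsilyloxy)-3,7,11-trimethyl-10-oxododeca-2,6,11-trienoic acid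
Conditions: Me3SnOH (8 equiv), BHT (trace), ClCH2CH2Cl, 80 °C; 0.1 M aq HCl wash
Reagents that add atoms: trimethyltin hydroxide, C[Sn](C)(C)O
Why: Ester cleavage with Me3SnOH is a tin-assisted acyl substitution that runs near neutrality, so the enone, the β-silyloxy ketone and both silyl ethers, all of which aqueous hydroxide would attack, should survive.

Step 9
Reactants: 14 trienoic acid
Product: 15 (2E,5S,6E,8R)-8-(tert-butyldimethylsilyloxy)-5-(tert-butyldiphenylsilyloxy)-3,7,11-trimethyl-10-oxododeca-2,6,11-trienoyl chloride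
Conditions: 1-chloro-N,N,2-trimethylprop-1-en-1-amine (1.2 equiv), CH2Cl2, 0 to 23 °C; concentrated and used at once
Reagents that add atoms: 1-chloro-N,N,2-trimethylprop-1-en-1-amine, CC(C)=C(Cl)N(C)C
Why: Acid chloride formation with an α-chloroenamine is neutral and gives only an amide as co-product, so no HCl arises that could endanger the allylic silyl ethers.

Step 10
Reactants: 15 trienoyl chloride
Product: 17 (1R,4S,5R,7R)-7-[(1R)-1-(tert-butyldimethylsilyloxy)-4-methyl-3-oxopent-4-en-1-yl]-4-(tert-butyldiphenylsilyloxy)-7-methyl-2-methylidenebicyclo[3.1.1]heptan-6-one, via vinylketene 16 (not isolated)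
Conditions: Et3N (5 equiv), BHT (trace), toluene, 110 °C, 15 added by syringe pump over 8 h (final 0.005 M)
Reagents that add atoms: none
Why: Et3N removes HCl from 15 by 1,4-elimination through the C3 methyl group, which in the E acid chloride lies cis to the acyl group, and the resulting vinylketene 16 adds to the C10=C11 alkene in a concerted, asynchronous thermal [2+2] in which the electrophilic ketene carbon C5 bonds first to the less substituted C11 while the positive charge developing on the fully substituted C10 is quenched by the ketene α-carbon C4. The closest known reaction type is the intramolecular vinylketene–alkene cycloaddition of 3-methylalka-2,6-dienoyl chlorides, which gives 2-methylidenebicyclo[3.1.1]heptan-6-ones of the chrysanthenone and bergamotene kind. Two rings close in the one event: the four-membered ring C4–C5–C11–C10 by the [2+2] union itself, and the six-membered ring C11–C1–C2–C3–C4–C5 because the three-atom tether C3–C2–C1 together with the polarisation of the alkene enforces the crossed (bridged) orientation and excludes the fused one. C10 is set by suprafacial addition to the E alkene, which keeps its methyl group cis to C1 and hence over the C1–C3 bridge and sends the C9 chain to the opposite face beside C5, while C4 and C11 must be bridged cis by the short tether, so the absolute sense of all three centres depends only on which alkene face is attacked. That π-facial selectivity is the one the step needs, and the C1 stereocentre secures it: 1,3-allylic strain against the C10 methyl group lets only the C1 hydrogen point toward that methyl, so the tether delivers the ketene to one face while the OTBDPS group stays on the other and ends on the C5 side of the new ring, a bias expected to dominate that of the C9 ether. Chemoselectivity follows from the isopropenyl ketone being electron-poor and out of reach, and any vinylketene formed by deprotonation at C2 can return to 15 by reprotonation, so only the productive isomer is drained.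

Step 11
Reactants: 17 bicyclic cyclobutanone enone
Product: 19 (1S,4R,5R,9R,10R,11R)-9-(tert-butyldimethylsilyloxy)-1-(tert-butyldiphenylsilyloxy)-5-hydroxylongipin-3(15)-en-7-one, via copper enolate 18 (not isolated)
Conditions: [(Ph3P)CuH]6 (0.4 equiv of hexamer), toluene, −40 to 23 °C; aq NH4Cl
Reagents that add atoms: none
Why: Proposed new method: hydride transfer from the monovalent copper hydride to the CH2 terminus of the isopropenyl ketone creates the second C6 methyl group and copper enolate 18, whose chain hangs from C10 on the cyclobutane face opposite the C1–C3 bridge and directly below the C5 carbonyl, so C6 adds to C5, closes the seven-membered ring and forces the new hydroxyl toward the C1–C3 bridge (C5 R), the relief of cyclobutanone angle strain on rehybridisation holding the aldol equilibrium on the product side; the closest known reaction type is the conjugate reduction–aldol cyclisation of keto enones with the same reagent, established for five- and six-membered rings but not for a seven-membered ring, a cyclobutanone acceptor or a fully substituted enolate carbon.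

Step 12
Reactants: 19 tricyclic C5 carbinol
Product: 20 (1S,4R,5R,9R,10R,11R)-1-(tert-butyldiphenylsilyloxy)-5,9-dihydroxylongipin-3(15)-en-7-one
Conditions: HF·pyridine, pyridine, THF, 0 to 23 °C
Reagents that add atoms: none
Why: Selective desilylation with buffered HF cleaves a TBS ether much faster than a TBDPS ether, and the medium is too weakly acidic to protonate the pinene-like exocyclic alkene or to dehydrate either β-hydroxyl.

Step 13
Reactants: 20 C9 hydroxy C7 ketone
Product: 21 (1S,4R,5R,7R,9R,10R,11R)-1-(tert-butyldiphenylsilyloxy)-5,7-dihydroxylongipin-3(15)-en-9-yl 2-methylpropanoate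
Conditions: iPrCHO (6 equiv), SmI2 (0.3 equiv), THF, −10 °C
Reagents that add atoms: isobutyraldehyde, CC(C)C=O
Why: In the Evans–Tishchenko reduction the C9 hydroxyl forms a hemiacetal with isobutyraldehyde on a trivalent samarium centre (generated from the divalent SmI2 and the aldehyde) and passes its hydride across the ring to the C7 carbonyl from the face bearing O9, which sets C7 as R with the new hydroxyl trans (1,3-anti) to O9 and leaves the isobutyryl group on O9, while the C5 hydroxyl lies antiperiplanar to C7 and cannot compete.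

Step 14
Reactants: 21 C9 isobutyrate diol
Product: 22 (1S,4R,5R,7R,9R,10R,11R)-1-(tert-butyldiphenylsilyloxy)-5-hydroxy-7-(triethylsilyloxy)longipin-3(15)-en-9-yl 2-methylpropanoate
Conditions: TESCl, imidazole, DMF, 0 to 23 °C
Reagents that add atoms: triethylsilyl chloride, CC[Si](Cl)(CC)CC
Why: Silyl ether formation with a silyl chloride distinguishes the secondary C7 hydroxyl from the tertiary, buried C5 hydroxyl, which does not react under these mild conditions.

Step 15
Reactants: 22 C7 triethylsilyl ether
Product: 23 (1S,4R,5R,7R,9R,10R,11R)-1-(tert-butyldiphenylsilyloxy)-5-(2-methoxy-2-oxoacetoxy)-7-(triethylsilyloxy)longipin-3(15)-en-9-yl 2-methylpropanoate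
Conditions: ClCOCO2Me (3 equiv), DMAP (4 equiv), CH2Cl2, 0 to 40 °C
Reagents that add atoms: methyl oxalyl chloride, COC(=O)C(=O)Cl
Why: DMAP-mediated acylation with the small, very electrophilic methyl oxalyl chloride is the usual way to activate a tertiary alcohol for radical deoxygenation, and with C7 already reduced no retro-aldol path is open at C5.

Step 16
Reactants: 23 C5 methyl oxalate
Product: 24 (1S,4R,5S,7R,9R,10R,11R)-1-(tert-butyldiphenylsilyloxy)-7-(triethylsilyloxy)longipin-3(15)-en-9-yl 2-methylpropanoate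
Conditions: Bu3SnH (5 equiv, 0.5 M), AIBN (0.2 equiv), toluene, 100 °C
Reagents that add atoms: none
Why: Radical deoxygenation of a tertiary methyl oxalate (Barton–McCombie type chain) gives the C5 cyclobutyl radical, which can accept hydrogen only on the face toward the C1–C3 bridge because C6 is tied to the opposite face, so C5 emerges S as in the target, and the high stannane concentration lets hydrogen transfer outrun β-scission of the four-membered ring.

Step 17
Reactants: 24 C5-deoxygenated bis-silyl ether
Product: 25 (1S,4R,5S,7R,9R,10R,11R)-1-(tert-butyldiphenylsilyloxy)-7-hydroxylongipin-3(15)-en-9-yl 2-methylpropanoate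
Conditions: PPTS (cat.), MeOH–CH2Cl2 (1:1), 0 to 23 °C
Reagents that add atoms: none
Why: Acid-catalysed methanolysis removes a TES ether far faster than a TBDPS ether, and the pyridinium acid is too weak to touch the ester or the exocyclic alkene.

Step 18
Reactants: 25 C7 alcohol
Product: 26 (1S,4R,5S,7R,9R,10R,11R)-1-(tert-butyldiphenylsilyloxy)-7-(2-methylprop-2-enoyloxy)longipin-3(15)-en-9-yl 2-methylpropanoate
Conditions: methacrylic anhydride, Et3N, DMAP, BHT (trace), CH2Cl2, 23 to 40 °C
Reagents that add atoms: methacrylic anhydride, C=C(C)C(=O)OC(=O)C(C)=C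
Why: DMAP-catalysed acyl transfer esterifies the only free hydroxyl with retention at C7, and the methacrylate is introduced only now because it would not survive the stannane step.

Step 19
Reactants: 26 diester with silylated C1
Product: 27 (1S,4R,5S,7R,9R,10R,11R)-1-hydroxy-7-(2-methylprop-2-enoyloxy)longipin-3(15)-en-9-yl 2-methylpropanoate
Conditions: TBAF, AcOH (1:1), THF, 23 °C
Reagents that add atoms: none
Why: Fluoride-mediated desilylation buffered with acetic acid avoids both the acid that could rearrange the pinene-like alkene and the free alkoxide that could attack the esters, and neither ester is within reach of O1 for acyl migration.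

Step 20
Reactants: 27 C1 alcohol
Product: 28 (4R,5S,7R,9R,10R,11R)-7-(2-methylprop-2-enoyloxy)-1-oxolongipin-3(15)-en-9-yl 2-methylpropanoate
Conditions: DMP (1,1,1-triacetoxy-1,2-benziodoxol-3(1H)-one), pyridine, CH2Cl2, 0 to 23 °C
Reagents that add atoms: none
Why: Periodinane oxidation of a secondary alcohol is mild and neutral, erases the temporary C1 centre and leaves both esters and both alkenes alone.

Step 21
Reactants: 28 β,γ-unsaturated ketone
Product: 29 (4R,5S,7R,9R,10R,11R)-7-(2-methylprop-2-enoyloxy)-1-oxolongipin-2-en-9-yl 2-methylpropanoate (CNP0214356.1)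
Conditions: DBU (0.2 equiv), CH2Cl2, 0 to 23 °C
Reagents that add atoms: none
Why: Base-catalysed alkene isomerisation through the C2 dienolate moves the exocyclic double bond into conjugation as the more stable trisubstituted enone, and the only other α-position, C11, is a cyclobutane bridgehead that cannot epimerise.

**Compound list**

1 | 2,2-dimethoxyacetaldehyde | COC(OC)C=O | starting material
2 | 2-(triphenylphosphoranylidene)propanal | CC(C=O)=P(c1ccccc1)(c1ccccc1)c1ccccc1 | starting material
3 | (E)-4,4-dimethoxy-2-methylbut-2-enal | COC(OC)/C=C(\C)C=O | intermediate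
4 | 3-methylbut-3-en-2-one | CC(=O)C(C)=C | starting material
5 | 3-methylbuta-1,3-dien-2-yl diisopinocampheylborinate (ligands from (+)-α-pinene; not isolated) | C=C(C)C(=C)OB([C@@H]1C[C@@H]2C[C@H]([C@H]1C)C2(C)C)[C@@H]1C[C@@H]2C[C@H]([C@H]1C)C2(C)C | intermediate
6 | (5R,6E)-5-hydroxy-8,8-dimethoxy-2,6-dimethylocta-1,6-dien-3-one | COC(OC)/C=C(\C)[C@H](O)CC(=O)C(C)=C | intermediate
7 | (5R,6E)-5-(tert-butyldimethylsilyloxy)-8,8-dimethoxy-2,6-dimethylocta-1,6-dien-3-one | COC(OC)/C=C(\C)[C@H](O[Si](C)(C)C(C)(C)C)CC(=O)C(C)=C | intermediate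
8 | (2E,4R)-4-(tert-butyldimethylsilyloxy)-3,7-dimethyl-6-oxoocta-2,7-dienal | O=C/C=C(\C)[C@H](O[Si](C)(C)C(C)(C)C)CC(=O)C(C)=C | intermediate
9 | methyl 3-methylbut-2-enoate | COC(=O)C=C(C)C | starting material
10 | lithium dienolate of 9 (not isolated) | [Li]OC(OC)=CC(C)=C | intermediate
11 | tert-butyl[(1-methoxy-3-methylbuta-1,3-dien-1-yl)oxy]dimethylsilane | COC(O[Si](C)(C)C(C)(C)C)=CC(C)=C | intermediate
12 | methyl (2E,5S,6E,8R)-8-(tert-butyldimethylsilyloxy)-5-hydroxy-3,7,11-trimethyl-10-oxododeca-2,6,11-trienoate | COC(=O)/C=C(\C)C[C@H](O)/C=C(\C)[C@H](O[Si](C)(C)C(C)(C)C)CC(=O)C(C)=C | intermediate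
13 | methyl (2E,5S,6E,8R)-8-(tert-butyldimethylsilyloxy)-5-(tert-butyldiphenylsilyloxy)-3,7,11-trimethyl-10-oxododeca-2,6,11-trienoate | COC(=O)/C=C(\C)C[C@H](O[Si](c1ccccc1)(c1ccccc1)C(C)(C)C)/C=C(\C)[C@H](O[Si](C)(C)C(C)(C)C)CC(=O)C(C)=C | intermediate
14 | (2E,5S,6E,8R)-8-(tert-butyldimethylsilyloxy)-5-(tert-butyldiphenylsilyloxy)-3,7,11-trimethyl-10-oxododeca-2,6,11-trienoic acid | OC(=O)/C=C(\C)C[C@H](O[Si](c1ccccc1)(c1ccccc1)C(C)(C)C)/C=C(\C)[C@H](O[Si](C)(C)C(C)(C)C)CC(=O)C(C)=C | intermediate
15 | (2E,5S,6E,8R)-8-(tert-butyldimethylsilyloxy)-5-(tert-butyldiphenylsilyloxy)-3,7,11-trimethyl-10-oxododeca-2,6,11-trienoyl chloride | O=C(Cl)/C=C(\C)C[C@H](O[Si](c1ccccc1)(c1ccccc1)C(C)(C)C)/C=C(\C)[C@H](O[Si](C)(C)C(C)(C)C)CC(=O)C(C)=C | intermediate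
16 | (5S,6E,8R)-8-(tert-butyldimethylsilyloxy)-5-(tert-butyldiphenylsilyloxy)-7,11-dimethyl-3-methylidenedodeca-1,6,11-triene-1,10-dione (vinylketene; not isolated) | O=C=CC(=C)C[C@H](O[Si](c1ccccc1)(c1ccccc1)C(C)(C)C)/C=C(\C)[C@H](O[Si](C)(C)C(C)(C)C)CC(=O)C(C)=C | intermediate
17 | (1R,4S,5R,7R)-7-[(1R)-1-(tert-butyldimethylsilyloxy)-4-methyl-3-oxopent-4-en-1-yl]-4-(tert-butyldiphenylsilyloxy)-7-methyl-2-methylidenebicyclo[3.1.1]heptan-6-one (longipinane locants 1S,4R,9R,10R,11R; C10 methyl over the C1–C3 bridge, O1 on the C5 side) | C=C(C)C(=O)C[C@@H](O[Si](C)(C)C(C)(C)C)[C@@]2(C)[C@@H]3[C@@H](O[Si](c4ccccc4)(c4ccccc4)C(C)(C)C)CC(=C)[C@H]2C3=O | intermediate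
18 | copper enolate of 17 at C6/C7 (monovalent copper, Ph3P ligand omitted from the SMILES; not isolated) | CC(C)=C(O[Cu])C[C@@H](O[Si](C)(C)C(C)(C)C)[C@@]2(C)[C@@H]3[C@@H](O[Si](c4ccccc4)(c4ccccc4)C(C)(C)C)CC(=C)[C@H]2C3=O | intermediate
19 | (1S,4R,5R,9R,10R,11R)-9-(tert-butyldimethylsilyloxy)-1-(tert-butyldiphenylsilyloxy)-5-hydroxylongipin-3(15)-en-7-one | O=C1C[C@@H](O[Si](C)(C)C(C)(C)C)[C@@]2(C)[C@@H]3[C@@H](O[Si](c4ccccc4)(c4ccccc4)C(C)(C)C)CC(=C)[C@H]2[C@]3(O)C1(C)C | intermediate
20 | (1S,4R,5R,9R,10R,11R)-1-(tert-butyldiphenylsilyloxy)-5,9-dihydroxylongipin-3(15)-en-7-one | O=C1C[C@@H](O)[C@@]2(C)[C@@H]3[C@@H](O[Si](c4ccccc4)(c4ccccc4)C(C)(C)C)CC(=C)[C@H]2[C@]3(O)C1(C)C | intermediate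
21 | (1S,4R,5R,7R,9R,10R,11R)-1-(tert-butyldiphenylsilyloxy)-5,7-dihydroxylongipin-3(15)-en-9-yl 2-methylpropanoate | O[C@@H]1C[C@@H](OC(=O)C(C)C)[C@@]2(C)[C@@H]3[C@@H](O[Si](c4ccccc4)(c4ccccc4)C(C)(C)C)CC(=C)[C@H]2[C@]3(O)C1(C)C | intermediate
22 | (1S,4R,5R,7R,9R,10R,11R)-1-(tert-butyldiphenylsilyloxy)-5-hydroxy-7-(triethylsilyloxy)longipin-3(15)-en-9-yl 2-methylpropanoate | CC[Si](CC)(CC)O[C@@H]1C[C@@H](OC(=O)C(C)C)[C@@]2(C)[C@@H]3[C@@H](O[Si](c4ccccc4)(c4ccccc4)C(C)(C)C)CC(=C)[C@H]2[C@]3(O)C1(C)C | intermediate
23 | (1S,4R,5R,7R,9R,10R,11R)-1-(tert-butyldiphenylsilyloxy)-5-(2-methoxy-2-oxoacetoxy)-7-(triethylsilyloxy)longipin-3(15)-en-9-yl 2-methylpropanoate | CC[Si](CC)(CC)O[C@@H]1C[C@@H](OC(=O)C(C)C)[C@@]2(C)[C@@H]3[C@@H](O[Si](c4ccccc4)(c4ccccc4)C(C)(C)C)CC(=C)[C@H]2[C@]3(OC(=O)C(=O)OC)C1(C)C | intermediate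
24 | (1S,4R,5S,7R,9R,10R,11R)-1-(tert-butyldiphenylsilyloxy)-7-(triethylsilyloxy)longipin-3(15)-en-9-yl 2-methylpropanoate | CC[Si](CC)(CC)O[C@@H]1C[C@@H](OC(=O)C(C)C)[C@@]2(C)[C@@H]3[C@@H](O[Si](c4ccccc4)(c4ccccc4)C(C)(C)C)CC(=C)[C@H]2[C@@H]3C1(C)C | intermediate
25 | (1S,4R,5S,7R,9R,10R,11R)-1-(tert-butyldiphenylsilyloxy)-7-hydroxylongipin-3(15)-en-9-yl 2-methylpropanoate | O[C@@H]1C[C@@H](OC(=O)C(C)C)[C@@]2(C)[C@@H]3[C@@H](O[Si](c4ccccc4)(c4ccccc4)C(C)(C)C)CC(=C)[C@H]2[C@@H]3C1(C)C | intermediate
26 | (1S,4R,5S,7R,9R,10R,11R)-1-(tert-butyldiphenylsilyloxy)-7-(2-methylprop-2-enoyloxy)longipin-3(15)-en-9-yl 2-methylpropanoate | C=C(C)C(=O)O[C@@H]1C[C@@H](OC(=O)C(C)C)[C@@]2(C)[C@@H]3[C@@H](O[Si](c4ccccc4)(c4ccccc4)C(C)(C)C)CC(=C)[C@H]2[C@@H]3C1(C)C | intermediate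
27 | (1S,4R,5S,7R,9R,10R,11R)-1-hydroxy-7-(2-methylprop-2-enoyloxy)longipin-3(15)-en-9-yl 2-methylpropanoate | C=C(C)C(=O)O[C@@H]1C[C@@H](OC(=O)C(C)C)[C@@]2(C)[C@@H]3[C@@H](O)CC(=C)[C@H]2[C@@H]3C1(C)C | intermediate
28 | (4R,5S,7R,9R,10R,11R)-7-(2-methylprop-2-enoyloxy)-1-oxolongipin-3(15)-en-9-yl 2-methylpropanoate | C=C(C)C(=O)O[C@@H]1C[C@@H](OC(=O)C(C)C)[C@@]2(C)[C@@H]3C(=O)CC(=C)[C@H]2[C@@H]3C1(C)C | intermediate
29 | (4R,5S,7R,9R,10R,11R)-7-(2-methylprop-2-enoyloxy)-1-oxolongipin-2-en-9-yl 2-methylpropanoate (CNP0214356.1) | C=C(C)C(=O)O[C@@H]1C[C@@H](OC(=O)C(C)C)[C@@]2(C)[C@@H]3C(=O)C=C(C)[C@H]2[C@@H]3C1(C)C | target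

**Step count and risks**

Total step count: 21. Longest linear sequence: 20 (steps 1 to 4 and 6 to 21; step 5 is a one-step branch).

**Risk 1, step 11 (reductive aldol).**
- What may go wrong: plain 1,4-reduction without ring closure. A fully substituted enolate carbon has to bond to a carbonyl flanked by two bridgeheads through a seven-membered transition state, and the enolate may simply be protonated on work-up.
- Fallback, from 17 back to 19: the same enolate is stored and then released by electron transfer. A 1,4-hydrosilylation of 17 with Et3SiH and catalytic RhCl(PPh3)3 should give the triethylsilyl enol ether F1. NBS in THF at −78 °C converts it into the tertiary α-bromo ketone F2. SmI2 (divalent samarium, 2.2 equiv) in THF at −78 °C removes the bromine reductively and triggers an intramolecular Reformatsky-type aldol. That reaction is known to close medium rings because the oxophilic metal binds both oxygens. The route is rejoined at 19.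

**Risk 2, step 10 (cycloaddition).**
- What may go wrong: a slow cycloaddition, because both allylic C–O bonds withdraw electron density from the alkene. This leaves time for ketene oligomerisation, for base-induced loss of the C9 silyloxy group β to the C7 ketone, for vinylogous elimination of the C1 silyloxy group and for thermal polymerisation of the enone. Incomplete facial selectivity is a lesser concern.
- Fallback, from 13 back to 17: the heat- and base-sensitive enone is carried through the same cycloaddition in masked form.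
  - Luche reduction of 13 (NaBH4, CeCl3·7H2O, MeOH, −78 °C) should reduce only the C7 ketone to the C7 allylic alcohol F3 (both C7 epimers, of no consequence).
  - TESCl and imidazole give the C7 triethylsilyl ether F4.
  - The operations of steps 8 and 9 lead through the carboxylic acid F5 to the acid chloride F6.
  - With Et3N in toluene, or in xylene at 140 °C if the deactivated alkene demands it, F6 should pass through the vinylketene F7 to the C7-silyloxy cycloadduct F8. No β-silyloxy ketone or polymerisable enone is then present.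
  - PPTS in MeOH frees the allylic alcohol F9, and DMP or MnO2 restores the enone of 17.

**Risk 3, step 15 (activation of the C5 hydroxyl).**
- What may go wrong: no acylation. The hydroxyl is tertiary, adjoins the C6 gem-dimethyl carbon and lies next to the C1 silyl ether on the same side of the six-membered ring, so a bulky acylpyridinium ion may not reach it.
- Fallback, from 22 back to 24: activation is switched from acyl transfer to addition of the alkoxide to a small linear electrophile. KHMDS (1.0 equiv, THF, −78 °C), then CS2 and MeI should give the S-methyl xanthate F10. Tertiary xanthates usually decompose by Chugaev elimination. This one cannot, because every β-hydrogen sits on a bridgehead and C6 has none. A classical Barton–McCombie reduction with Bu3SnH and AIBN then delivers 24.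

Further compounds
F1 | step 11 | triethylsilyl enol ether of 17 (C7–OSiEt3, C6=CMe2) | CC(C)=C(O[Si](CC)(CC)CC)C[C@@H](O[Si](C)(C)C(C)(C)C)[C@@]2(C)[C@@H]3[C@@H](O[Si](c4ccccc4)(c4ccccc4)C(C)(C)C)CC(=C)[C@H]2C3=O
F2 | step 11 | C6 tertiary α-bromo ketone derived from 17 | CC(C)(Br)C(=O)C[C@@H](O[Si](C)(C)C(C)(C)C)[C@@]2(C)[C@@H]3[C@@H](O[Si](c4ccccc4)(c4ccccc4)C(C)(C)C)CC(=C)[C@H]2C3=O
F3 | step 10 | methyl (2E,5S,6E,8R)-8-(tert-butyldimethylsilyloxy)-5-(tert-butyldiphenylsilyloxy)-10-hydroxy-3,7,11-trimethyldodeca-2,6,11-trienoate (C10 epimers) | COC(=O)/C=C(\C)C[C@H](O[Si](c1ccccc1)(c1ccccc1)C(C)(C)C)/C=C(\C)[C@H](O[Si](C)(C)C(C)(C)C)CC(O)C(C)=C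
F4 | step 10 | 10-O-triethylsilyl ether of F3 | COC(=O)/C=C(\C)C[C@H](O[Si](c1ccccc1)(c1ccccc1)C(C)(C)C)/C=C(\C)[C@H](O[Si](C)(C)C(C)(C)C)CC(O[Si](CC)(CC)CC)C(C)=C
F5 | step 10 | carboxylic acid from F4 | OC(=O)/C=C(\C)C[C@H](O[Si](c1ccccc1)(c1ccccc1)C(C)(C)C)/C=C(\C)[C@H](O[Si](C)(C)C(C)(C)C)CC(O[Si](CC)(CC)CC)C(C)=C
F6 | step 10 | acid chloride from F5 | O=C(Cl)/C=C(\C)C[C@H](O[Si](c1ccccc1)(c1ccccc1)C(C)(C)C)/C=C(\C)[C@H](O[Si](C)(C)C(C)(C)C)CC(O[Si](CC)(CC)CC)C(C)=C
F7 | step 10 | vinylketene from F6 (not isolated) | O=C=CC(=C)C[C@H](O[Si](c1ccccc1)(c1ccccc1)C(C)(C)C)/C=C(\C)[C@H](O[Si](C)(C)C(C)(C)C)CC(O[Si](CC)(CC)CC)C(C)=C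
F8 | step 10 | cycloadduct with C7 triethylsilyloxy group in place of the C7 ketone of 17 (C7 epimers) | C=C(C)C(O[Si](CC)(CC)CC)C[C@@H](O[Si](C)(C)C(C)(C)C)[C@@]2(C)[C@@H]3[C@@H](O[Si](c4ccccc4)(c4ccccc4)C(C)(C)C)CC(=C)[C@H]2C3=O
F9 | step 10 | C7 allylic alcohol from F8 (C7 epimers) | C=C(C)C(O)C[C@@H](O[Si](C)(C)C(C)(C)C)[C@@]2(C)[C@@H]3[C@@H](O[Si](c4ccccc4)(c4ccccc4)C(C)(C)C)CC(=C)[C@H]2C3=O
F10 | step 15 | O5 S-methyl xanthate of 22 | CC[Si](CC)(CC)O[C@@H]1C[C@@H](OC(=O)C(C)C)[C@@]2(C)[C@@H]3[C@@H](O[Si](c4ccccc4)(c4ccccc4)C(C)(C)C)CC(=C)[C@H]2[C@]3(OC(=S)SC)C1(C)C
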